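The ratio I follow in this flask is side product to target, taken as a share: side product over side product plus target. Birch is the flask asked about, followed so far. Ash is an earlier run at twice the concentration.

all flasks: free catalyst 0.1 mol%

|  | starting material | reagent | remark | time |
|---|---|---|---|---|
| birch | 0.50 M | 1 equiv | the very flask that is asked about, followed so far |  |
| ash | 1 M | 1 equiv | run made earlier |  |
| flask | 0.50 M | 1.00 equiv |  | 80 min |

- birch (time / min: side product / %, target / %): 2.50: 2.3, 17.7; 5.00: 4.6, 37.9; 6.00: 4.9, 45.2; 10.0: 6.8, 65.8; 12.0: 6.5, 72.8; 15.0: 6.0, 78.9
- ash (time / min: side product / %, target / %): 2.50: 4.7, 37.8; 4.00: 4.7, 56.8; 6.00: 5.9, 72.3; 10.0: 6.4, 87.5; 15.0: 6.8, 92.4; 20.0: 6.4, 93.4; 30.0: 7.3, 93.5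

(readings scatter by 0.5 percentage points)

- percent here means starting material units held: one side product counts as two

1. share of side product in side product plus target at 25 s
2. share of side product in side product plus target at 6.0 min
3. share of side product in side product plus target at 80 min

A rate constant tells how fast one step goes, while a share compares two amounts made over the same time, so a delay that holds back both products alike drops out of it. That is why I reckon the share directly, and not each product on its own. Birch's first reading gives 11.5% and its second gives 10.8%, so the share falls slowly, and the large part of the answer is already read. What remains is the correction. Running that slope back from 2.50 min to 25 s adds 0.56 percentage points, which is small beside the share itself. The first reading plus this correction is what I call the early share, 12.1%. It remains a reading, since a peak of 2.3% carries 0.5 points; ash at its own first reading, 2.50 min, reads 11.1%.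

The middle time needs no reckoning: birch at 6.0 min reads 9.78%. For 80 min I take ash's last reading, made at 30.0 min, 7.24%.

The forecast gives 30%, 10.2% and 6.9%. It parts from me at the early time, 30% against 12.1%, on these grounds: “At 25 s the catalytic target is only about 1%, while side product is about 0.55%”.

The flask gives 12.4%, 9.94% and 6.67%, which puts the forecast 18 points too high at 25 s. In the scheme, both products come from open intermediate, which in this flask stands at 11.4% after 8.00 min.

    starting material + free catalyst ⇌ free catalyst + open intermediate (K = 2.10, k = 520 /M/min)
    free catalyst + open intermediate ⇌ catalyst intermediate (K = 120 /M, k = 1400 /M/min)
    reagent + catalyst intermediate → free catalyst + target (k = 730 /M/min)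
    starting material + open intermediate → side product (k = 0.0920 /M/min)

Against the early share of 12.1%, this flask ends lower, at 6.67%. The neighbour charged with 0.400 equiv of reagent ends at 44.0%, which is 3.64 times that early share, with reagent, there the limiting reagent, at 0%.

Readings and results are simulated on assumed constants; scatter was added.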